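**Strategy.** Ring A (C1–C5) of this cis-fused daucane has oxygen at C2, an unsubstituted CH2 at C3 and the tertiary carbinol C4(OH)i-Pr next to the fusion carbon C5. This is the pattern of a 4-hydroxycyclopent-2-enone. The plan rests on forming C3–C4 by a Piancatelli rearrangement. In one operation it converts a planar 3-methyl-5-isopropyl-2-furylmethanol, two steps from a commercial furoate, into complete ring A with the C4 stereocentre and the C1=C5 enone. O2, C10, C6 and O4 all lie on one face, so ring B (C1, C5–C10) is added by a cis-specific [2+2] photocycloaddition, cyclobutene ozonolysis, two chelation-controlled additions and ring-closing metathesis.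

Key step: step 3

Numbering and faces: daucane numbering is used (C1 C–CH3, C2 CHOH, C3 CH2, C4 C(OH)i-Pr, C5 fusion CH, C6 CHOAng, C7 CH2, C8(CH3)–C9 epoxide, C10 CHOAng). β is the face of ring A that carries the C4–OH. α is the face that carries i-Pr, H-5 and the C1 methyl.

Assumption: the SMILES is read literally (1R,2S,4S,5R,6R,8S,9R,10R; H-5 and C1–CH3 cis; O2, C10, C6, O4 all β on ring A), so a stepwise conjugate addition/enolate trapping, which would set C6 and C10 trans, is not used; the catalyst antipode that gives (S)-6 must be found by experiment.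

**Step 1**
Reactants: 1 methyl 3-methyl-2-furoate; 2 2-chloropropane
Product: 3 methyl 5-isopropyl-3-methylfuran-2-carboxylate
Conditions: AlCl3 (2.2 equiv), CH2Cl2, 0 to 23 °C
Reagents that add atoms: 2-chloropropane (2), CC(C)Cl
Why: Friedel–Crafts alkylation, in which the ester occupies one α-position and tames the furan, so the isopropyl cation should attack the only free α-position, as is usual for 2-furoates.

**Step 2**
Reactants: 3 methyl 5-isopropyl-3-methylfuran-2-carboxylate
Product: 4 (5-isopropyl-3-methylfuran-2-yl)methanol
Conditions: LiAlH4, Et2O, 0 °C; basic aqueous work-up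
Reagents that add atoms: none
Why: Hydride reduction of an ester to the primary alcohol leaves the furan untouched, and the acid-sensitive product is carried on without storage.

**Step 3**
Reactants: 4 (5-isopropyl-3-methylfuran-2-yl)methanol
Product: 6 (S)-4-hydroxy-4-isopropyl-2-methylcyclopent-2-en-1-one, via methylidene-dihydrofuranol hemiketal 5 (not isolated)
Conditions: 3,3'-bis(2,4,6-triisopropylphenyl)-BINOL N-triflylphosphoramide (10 mol %, its enantiomer chosen for the (S)-enone), water-saturated CHCl3, 30 °C
Reagents that add atoms: water, O
Why: Proposed new method: the chiral acid ionises the primary carbinol of 4 (the two alkyl donors stabilise the furfuryl cation), the released water adds at the isopropyl-bearing furan carbon (= C4) to give 5, and ring opening gives a 1,4-dihydroxypentadienyl cation. The closest known reactions are the racemic aqueous Piancatelli rearrangement of 5-alkyl-2-furylcarbinols, the aza-Piancatelli rearrangement catalysed by chiral phosphoric acids, and the Nazarov cyclisation catalysed by chiral Brønsted acids; the new element is enantiocontrol with water as the nucleophile on a primary carbinol. Ring A closes by a thermal 4π conrotatory electrocyclisation between the former CH2OH carbon (C3) and C4, and proton loss from the resulting hydroxyallyl cation gives the enone. C4 is the only new stereocentre, and it is controlled by the chiral counter-anion, which is hydrogen-bonded to both hydroxyl groups of the cation and must fix the geometry of the i-Pr/OH terminus and bias the sense of conrotation. The step needs water attack at the substituted α-carbon to win over oligomerisation and over tautomerisation of the opened chain, and the isopropyl group helps by blocking the usual furan coupling site. Because the reaction is a net isomerisation, water-saturated solvent suffices, which keeps the achiral hydronium background low.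

**Step 4**
Reactants: 6 (S)-enone; 7 (Z)-1,2-dichloroethene
Product: 8 6,7-dichloro-4-hydroxy-4-isopropyl-1-methyl-cis-bicyclo[3.2.0]heptan-2-one (cyclobutane on the β face; mixture of C–Cl epimers)
Conditions: hν (medium-pressure mercury lamp, Pyrex filter), 7 (20 equiv), CH2Cl2, −20 °C
Reagents that add atoms: (Z)-1,2-dichloroethene (7), Cl/C=C\Cl
Why: Enone–alkene [2+2] photocycloaddition, in which the 5/4 fusion can only be cis so that C5–C6 and C1–C10 form on one face, and the alkene should approach syn to the small free C4–OH and anti to the isopropyl group, which sets C1 and C5.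

**Step 5**
Reactants: 8 dichloride photoadduct
Product: 9 (1R,4S,5S)-4-hydroxy-4-isopropyl-1-methylbicyclo[3.2.0]hept-6-en-2-one
Conditions: Zn dust, EtOH, 78 °C
Reagents that add atoms: none
Why: Reductive vicinal dehalogenation removes both C–Cl stereocentres, and because C1 is quaternary no dehydrochlorination towards the ketone can compete.

**Step 6**
Reactants: 9 hydroxy cyclobutene
Product: 10 C4 trimethylsilyl ether of 9
Conditions: 1-(trimethylsilyl)imidazole, CH2Cl2, 23 °C
Reagents that add atoms: 1-(trimethylsilyl)imidazole, C[Si](C)(C)n1ccnc1
Why: Silylation of a tertiary alcohol with a strong neutral silyl donor does not enolise the ketone, and it removes the O4 proton and the chelating ability of O4 before the aldehydes are released.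

**Step 7**
Reactants: 10 silyl ether
Product: 12 3-isopropyl-1-methyl-5-oxo-3-(trimethylsilyloxy)cyclopentane-1,2-dicarbaldehyde (both formyl groups and the silyloxy group β), via secondary ozonide 11 (not isolated)
Conditions: O3, CH2Cl2, −78 °C; PPh3, −78 to 0 °C; used crude
Reagents that add atoms: ozone, [O-][O+]=O
Why: Ozonolysis (Criegee mechanism) of the only, strained C=C bond with a neutral reductive work-up cuts C6–C10 and leaves C6 and C10 as cis formyl groups without touching C1, C4 or C5.

**Step 8**
Reactants: 12 dialdehyde; 13 vinylmagnesium bromide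
Product: 15 lactol between O10 and C6 (10-vinyl; C4–OH free; anomer mixture), via O4-trimethylsilyl lactol 14 (not isolated)
Conditions: MgBr2·OEt2, CH2Cl2, −78 °C; 13 (1.1 equiv, THF), −78 °C; then 1 M HCl, THF, 0 °C
Reagents that add atoms: vinylmagnesium bromide (13), C=C[Mg]Br
Why: Cram-chelate Grignard addition, in which magnesium bridges the C2 ketone and the C10 formyl oxygen and so activates this aldehyde over the unchelated, more crowded C6 formyl group, vinyl attack from the side of the C1 methyl (away from C5) sets the 10α-oxygen configuration, the alkoxide closes on C6 to a lactol that masks the second aldehyde and locks the cis arrangement, and dilute acid removes the silyl group.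

**Step 9**
Reactants: 15 lactol; 16 3-bromo-2-methylpropene
Product: 17 diene triol (ring A ketone with β-CH(OH)CH=CH2 at C1 and β-CH(OH)CH2C(CH3)=CH2 at C5; 6α- and 10α-oxygen configuration)
Conditions: In powder, THF–H2O 1:1, 23 °C
Reagents that add atoms: 3-bromo-2-methylpropene (16), C=C(C)CBr
Why: Barbier-type indium allylation in water reacts with lactols through the open hydroxy aldehyde and spares hindered ketones, and indium held by the free C4–OH and the C6 carbonyl forms a six-membered chelate that is attacked from the side of H-5, giving the 1,3-anti C4/C6 diol of the target.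

**Step 10**
Reactants: 17 diene triol
Product: 18 4β,6α,10α-trihydroxy-cis-dauc-8-en-2-one
Conditions: second-generation Grubbs catalyst (5 mol %), 1,4-benzoquinone (10 mol %), CH2Cl2 (2 mM), 40 °C
Reagents that add atoms: none
Why: Ring-closing metathesis of a vinyl carbinol with a 1,1-disubstituted alkene held cis on a cyclopentane closes the seven-membered ring with the trisubstituted C8=C9 bond and touches no stereocentre.

**Step 11**
Reactants: 18 alkene triol
Product: 19 8α,9α-epoxy-4β,6α,10α-trihydroxy-cis-daucan-2-one
Conditions: VO(acac)2 (5 mol %), t-BuOOH (decane), CH2Cl2, 0 °C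
Reagents that add atoms: tert-butyl hydroperoxide, CC(C)(C)OO
Why: Hydroxyl-directed vanadium-catalysed epoxidation delivers oxygen syn to the allylic 10α-OH (reinforced by the homoallylic 6α-OH and by the convex shape of the α face), which sets C8 and C9.

**Step 12**
Reactants: 19 epoxy triol; 20 angelic acid
Product: 22 6α,10α-diangeloyloxy-8α,9α-epoxy-4β-hydroxy-cis-daucan-2-one, via angelic 2,4,6-trichlorobenzoic anhydride 21 (not isolated)
Conditions: 20 (4 equiv), 2,4,6-Cl3C6H2COCl, Et3N, toluene, 23 °C; then 19, 80 °C
Reagents that add atoms: angelic acid (20), C/C=C(/C)C(=O)O; 2,4,6-trichlorobenzoyl chloride (atoms in 21 only), O=C(Cl)c1c(Cl)cc(Cl)cc1Cl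
Why: Yamaguchi-type mixed-anhydride esterification without a nucleophilic catalyst is the established way to install angelates without Z-to-E isomerisation, and only the two secondary alcohols should react because the tertiary C4–OH is inert.

**Step 13**
Reactants: 22 diangelate ketone
Product: 23 target CNP0265715.2
Conditions: (R)-2-methyl-CBS-oxazaborolidine (0.3 equiv), BH3·SMe2, THF, −20 °C; MeOH
Reagents that add atoms: none
Why: Corey–Bakshi–Shibata reduction is reagent-controlled, the ketone binding with quaternary C1 as the large and C3H2 as the small flank, so the (R)-catalyst should deliver hydride to the α face and give the 2β (2S) alcohol while the esters and the epoxide survive.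

**Compound list**

| No. | Name | SMILES | Role |
|---|---|---|---|
| 1 | methyl 3-methyl-2-furoate | COC(=O)c1occc1C | starting material |
| 2 | 2-chloropropane | CC(C)Cl | starting material |
| 3 | methyl 5-isopropyl-3-methylfuran-2-carboxylate | COC(=O)c1oc(C(C)C)cc1C | intermediate |
| 4 | (5-isopropyl-3-methylfuran-2-yl)methanol | OCc1oc(C(C)C)cc1C | intermediate |
| 5 | 2-isopropyl-4-methyl-5-methylidene-2,5-dihydrofuran-2-ol | C=C1OC(O)(C(C)C)C=C1C | intermediate |
| 6 | (S)-4-hydroxy-4-isopropyl-2-methylcyclopent-2-en-1-one | CC1=C[C@@](O)(C(C)C)CC1=O | intermediate |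
| 7 | (Z)-1,2-dichloroethene | Cl/C=C\Cl | starting material |
| 8 | dichlorocyclobutane photoadduct | ClC1C(Cl)[C@@]2(C)C(=O)C[C@](O)(C(C)C)[C@@H]12 | intermediate |
| 9 | (1R,4S,5S)-4-hydroxy-4-isopropyl-1-methylbicyclo[3.2.0]hept-6-en-2-one | C1=C[C@@]2(C)C(=O)C[C@](O)(C(C)C)[C@@H]12 | intermediate |
| 10 | C4 trimethylsilyl ether of 9 | C1=C[C@@]2(C)C(=O)C[C@](O[Si](C)(C)C)(C(C)C)[C@@H]12 | intermediate |
| 11 | secondary ozonide of 10 | C12OC(OO1)[C@@]3(C)C(=O)C[C@](O[Si](C)(C)C)(C(C)C)[C@@H]23 | intermediate |
| 12 | all-β keto dialdehyde silyl ether | O=C[C@@H]1[C@@](O[Si](C)(C)C)(C(C)C)CC(=O)[C@]1(C)C=O | intermediate |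
| 13 | vinylmagnesium bromide | C=C[Mg]Br | starting material |
| 14 | O4-trimethylsilyl lactol | OC1O[C@@H](C=C)[C@@]2(C)C(=O)C[C@](O[Si](C)(C)C)(C(C)C)[C@@H]12 | intermediate |
| 15 | O10–C6 lactol, C4–OH free | OC1O[C@@H](C=C)[C@@]2(C)C(=O)C[C@](O)(C(C)C)[C@@H]12 | intermediate |
| 16 | 3-bromo-2-methylpropene | C=C(C)CBr | starting material |
| 17 | diene triol | O[C@H](CC(C)=C)[C@@H]1[C@@](O)(C(C)C)CC(=O)[C@]1(C)[C@@H](O)C=C | intermediate |
| 18 | 4β,6α,10α-trihydroxy-cis-dauc-8-en-2-one | O[C@@H]1CC(C)=C[C@H](O)[C@@]2(C)C(=O)C[C@](O)(C(C)C)[C@@H]12 | intermediate |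
| 19 | 8α,9α-epoxy triol ketone | O[C@@H]1C[C@]2(C)O[C@@H]2[C@H](O)[C@@]2(C)C(=O)C[C@](O)(C(C)C)[C@@H]12 | intermediate |
| 20 | angelic acid | C/C=C(/C)C(=O)O | starting material |
| 21 | angelic 2,4,6-trichlorobenzoic anhydride | C/C=C(/C)C(=O)OC(=O)c1c(Cl)cc(Cl)cc1Cl | intermediate |
| 22 | diangelate epoxy ketone | C/C=C(/C)C(=O)O[C@@H]1C[C@]2(C)O[C@@H]2[C@H](OC(=O)/C(C)=C\C)[C@@]2(C)C(=O)C[C@](O)(C(C)C)[C@@H]12 | intermediate |
| 23 | CNP0265715.2 | C/C=C(/C)C(=O)O[C@@H]1C[C@]2(C)O[C@@H]2[C@H](OC(=O)/C(C)=C\C)[C@@]2(C)[C@@H](O)C[C@](O)(C(C)C)[C@@H]12 | target |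

Total step count: 13. Longest linear sequence: 13 steps (1 to 23).

**Steps most likely to fail**

**Step 3.**
- **Risk:** asymmetric induction may be low, ionisation may be sluggish in the weakly polar medium, or the opened chain may tautomerise away before it cyclises.
- **Fallback (known chemistry, from 4 back to 6):** 4 is rearranged under the classical achiral conditions for 5-alkyl-2-furylcarbinols (ZnCl2, H2O–1,4-dioxane, reflux) to racemic 4-hydroxy-4-isopropyl-2-methylcyclopent-2-en-1-one F1. Reagent-controlled CBS reduction ((R)-2-methyl-CBS-oxazaborolidine, BH3·SMe2) converts both enantiomers into (1S)-carbinols. These are the cis-diol (1S,4S)-4-isopropyl-2-methylcyclopent-2-ene-1,4-diol F2 and the trans-diol (1S,4R)-4-isopropyl-2-methylcyclopent-2-ene-1,4-diol F3, which are diastereomers and are separated on silica gel. MnO2 in CH2Cl2 oxidises the secondary allylic alcohol of F2 back to the ketone and gives 6.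

**Step 4.**
- **Risk:** facial selectivity may be poor, or the hindered 2-methyl enone triplet may be trapped inefficiently by an external alkene.
- **Fallback (from 6 back to 9):** the two-carbon unit is tied to O4 so that it can only arrive on the β face. Compound 6 is silylated with chloro(ethynyl)dimethylsilane and imidazole to the ethynyldimethylsilyl ether F4. Irradiation brings about an intramolecular enone–alkyne [2+2] photocycloaddition, with first closure to the five-membered oxasilacycle, and gives the silacycle-fused cyclobutene F5. Protodesilylation with Bu4NF in wet THF frees C6–H and O4–H and gives 9.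

**Step 8.**
- **Risk:** chemoselectivity between the two formyl groups may be lost, or C5 may epimerise or the silyloxy group undergo β-elimination before the addition.
- **Fallback (from 9 back to 17):** the order of the two additions is reversed and a different selectivity principle is used. Unprotected 9 is ozonised (O3; PPh3) to the hydroxy dialdehyde F6. Indium and 16 in THF–H2O add first at C6, where chelation by the free C4–OH accelerates the reaction while the more electrophilic C10 formyl group rests as its hydrate, and this gives the O6–C10 lactol F7. Excess vinylmagnesium bromide 13 at −78 °C then adds to the opened, ketone-chelated C10 aldehyde and gives 17.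

**Further compounds**
F1 | step 3 | racemic 4-hydroxy-4-isopropyl-2-methylcyclopent-2-en-1-one | CC1=CC(O)(C(C)C)CC1=O
F2 | step 3 | (1S,4S)-4-isopropyl-2-methylcyclopent-2-ene-1,4-diol | CC1=C[C@@](O)(C(C)C)C[C@@H]1O
F3 | step 3 | (1S,4R)-4-isopropyl-2-methylcyclopent-2-ene-1,4-diol | CC1=C[C@](O)(C(C)C)C[C@@H]1O
F4 | step 4 | ethynyldimethylsilyl ether of 6 | CC1=C[C@@](O[Si](C)(C)C#C)(C(C)C)CC1=O
F5 | step 4 | silacycle-fused cyclobutene | C[Si]1(C)O[C@]2(C(C)C)CC(=O)[C@]3(C)C=C1[C@H]23
F6 | step 8 | all-β hydroxy keto dialdehyde | O=C[C@@H]1[C@@](O)(C(C)C)CC(=O)[C@]1(C)C=O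
F7 | step 8 | O6–C10 lactol carrying the methallyl group | OC1O[C@H](CC(C)=C)[C@@H]2[C@@](O)(C(C)C)CC(=O)[C@]12C
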